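**Plan**
Cuts: the acid is freed last from its tert-butyl ester. The ring methyl goes back to an enol triflate, so its carbon is read as a ketone. The ArO–CH2 bond is an oxa-Michael addition of umbelliferone to a 2-methylidene ketone, and that CH2 comes from formaldehyde.
Enabling feature: number the cyclohexene C1 (quaternary), C2 (CH–CH2OAr), C3 (=C–CH3), C4 (=CH), C5 (CH2), C6 (CH–isopropenyl). C2 then lies between a latent carbonyl carbon (C3) and its fully substituted α-carbon (C1), so C2 can be deleted: the ring is a cyclopentanone enlarged by one carbon through migration of C1.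
Forward: 2-methylcyclopent-2-enone takes up isopropenyl (C6) and then tert-butyl acrylate (C1), and LiCHBr2 adds to the C=O. Br/Li exchange gives a β-oxido carbenoid whose 1,2-shift turns the five- into the six-membered ring. The shift leaves the otherwise inaccessible C3=C2 enolate, which is trapped with CH2O.
Stereochemistry: C6 comes from a Cu-catalysed asymmetric conjugate addition. C1 comes from a Michael addition anti to isopropenyl, reinforced by (R)-1-phenylethylamine, and is retained in the shift. C2 comes from axial protonation of the enolate formed in the oxa-Michael step.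

Key step: step 4

Remark: ring locants in the text are those defined above. Stereocentres that a later step erases (C2 of 4, C2 of 15 and 16) are left open in the SMILES.

Step 1
Reactants: 1 2-methylcyclopent-2-en-1-one; 2 isopropenylmagnesium bromide
Product: 4 (3S)-2-methyl-3-(prop-1-en-2-yl)cyclopentan-1-one as a mixture of C2 epimers, via magnesium enolate 3 (not isolated)
Conditions: CuBr·SMe2 (5 mol %), chiral ferrocenyl diphosphine (Josiphos family, 6 mol %, enantiomer that delivers 3S), t-BuOMe, −75 °C; sat. aq NH4Cl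
Reagents that add atoms: isopropenylmagnesium bromide, C=C(C)[Mg]Br
Why: Cu-catalysed asymmetric conjugate addition of a Grignard reagent to an α-methyl cyclopentenone; the chiral Cu complex selects the enone face and sets the isopropenyl-bearing centre, while the α-centre is of no consequence because it becomes trigonal in step 2.

Step 2
Reactants: 4 (3S)-2-methyl-3-(prop-1-en-2-yl)cyclopentan-1-one; 5 (R)-1-phenylethylamine; 6 tert-butyl acrylate
Product: 9 tert-butyl 3-[(1R,5R)-1-methyl-2-oxo-5-(prop-1-en-2-yl)cyclopentyl]propanoate, via ketimine 7 (not isolated), via adduct ketimine 8 (not isolated)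
Conditions: 5, TsOH (cat.), PhMe, Dean–Stark; 6, THF, 50 °C; 20 % aq AcOH, rt
Reagents that add atoms: tert-butyl acrylate, C=CC(=O)OC(C)(C)C; water, O
Why: The ketimine reacts through its more substituted secondary-enamine tautomer in an aza-ene-like asymmetric Michael addition with internal N–H transfer, so only the methyl-bearing α-carbon is alkylated; the acrylate should approach anti to isopropenyl, a preference the (R)-auxiliary reinforces, which sets the quaternary centre with the propanoate arm trans to isopropenyl.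

Step 3
Reactants: 9 tert-butyl 3-[(1R,5R)-1-methyl-2-oxo-5-(prop-1-en-2-yl)cyclopentyl]propanoate; 10 dibromomethane
Product: 11 tert-butyl 3-[(1R,2R,5R)-2-(dibromomethyl)-2-hydroxy-1-methyl-5-(prop-1-en-2-yl)cyclopentyl]propanoate
Conditions: CH2Br2, LDA (added last), THF, −78 °C; AcOH, −78 °C
Reagents that add atoms: dibromomethane, BrCBr
Why: 1,2-addition of a lithium carbenoid (dibromomethyllithium made in the presence of the ketone) should occur from the face opposite the pseudo-axial methyl and the isopropenyl group; the new carbinol centre is lost again in step 4, and the tert-butyl ester is too hindered to compete.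

Step 4
Reactants: 11 tert-butyl 3-[(1R,2R,5R)-2-(dibromomethyl)-2-hydroxy-1-methyl-5-(prop-1-en-2-yl)cyclopentyl]propanoate; 12 formaldehyde
Product: 15 tert-butyl 3-[(1R,6R)-2-(hydroxymethyl)-1-methyl-3-oxo-6-(prop-1-en-2-yl)cyclohexyl]propanoate as C2 epimers, via dilithiated oxido carbenoid 13 (not isolated), via ring-enlarged lithium enolate 14 (not isolated)
Conditions: n-BuLi (2.05 equiv), THF, −95 °C, then to −50 °C; CH2O (gas from cracked paraformaldehyde), −78 °C; sat. aq NH4Cl
Reagents that add atoms: formaldehyde, C=O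
Why: The first equivalent of n-BuLi forms the alkoxide and the second exchanges one bromine faster than it attacks the hindered ester, giving β-oxido carbenoid 13; push from the oxido group and loss of LiBr drive a concerted 1,2-shift of a ring C–C bond to the carbenoid carbon, anti to the departing bromide, which gives lithium enolate 14 (β-oxido carbenoid one-carbon ring enlargement of a ketone, followed by an aldol reaction). No ring is closed anew: the five-membered ring is enlarged by insertion of the carbenoid carbon (future C2) between the carbinol carbon (future C3) and quaternary C1. The step needs migration of C1 and not of the ring CH2; the electron-poor carbenoid carbon selects the more substituted, more electron-rich tert-alkyl carbon, as in cationoid pinacol-type shifts, and the shift also relieves the congestion between C1 and the carbinol carbon. C1 migrates with retention and C6 is untouched, so both existing stereocentres are carried over. The enolate double bond lies only between C3 and C2, a regiochemistry that deprotonation of the ketone could not give because C2 is neopentyl-like, and the small electrophile formaldehyde attaches the last skeletal carbon there. The new centre C2 should arise mainly by axial attack anti to the C1 methyl, but its configuration does not matter because step 5 makes C2 trigonal.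

Step 5
Reactants: 15 tert-butyl 3-[(1R,6R)-2-(hydroxymethyl)-1-methyl-3-oxo-6-(prop-1-en-2-yl)cyclohexyl]propanoate
Product: 17 tert-butyl 3-[(1R,6R)-1-methyl-2-methylidene-3-oxo-6-(prop-1-en-2-yl)cyclohexyl]propanoate, via primary mesylate 16 (not isolated)
Conditions: MsCl, Et3N, CH2Cl2, 0 °C; DBU, rt
Reagents that add atoms: none
Why: Mesylation of the primary aldol hydroxyl and E1cB elimination (aldol dehydration) should give the same 2-methylidene ketone from both C2 epimers; no stereocentre is formed, and quaternary C1 excludes an endocyclic alternative.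

Step 6
Reactants: 17 tert-butyl 3-[(1R,6R)-1-methyl-2-methylidene-3-oxo-6-(prop-1-en-2-yl)cyclohexyl]propanoate; 18 umbelliferone (7-hydroxycoumarin)
Product: 19 tert-butyl 3-[(1R,2R,6R)-1-methyl-3-oxo-2-{[(2-oxo-2H-chromen-7-yl)oxy]methyl}-6-(prop-1-en-2-yl)cyclohexyl]propanoate
Conditions: 18 (1.3 equiv), Cs2CO3 (10 mol %), MeCN, 0 °C
Reagents that add atoms: umbelliferone, Oc1ccc2ccc(=O)oc2c1
Why: Base-catalysed oxa-Michael addition of the acidic phenol to the unhindered exocyclic CH2 of the s-cis enone; the resulting C3=C2 enolate should be protonated axially, on the face opposite the pseudo-axial C1 methyl, which places CH2OAr equatorial and cis to that methyl (2R), expected also to be the more stable epimer.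

Step 7
Reactants: 19 tert-butyl 3-[(1R,2R,6R)-1-methyl-3-oxo-2-{[(2-oxo-2H-chromen-7-yl)oxy]methyl}-6-(prop-1-en-2-yl)cyclohexyl]propanoate; 20 N-phenylbis(trifluoromethanesulfonimide)
Product: 22 tert-butyl 3-[(1R,2R,6R)-1-methyl-2-{[(2-oxo-2H-chromen-7-yl)oxy]methyl}-6-(prop-1-en-2-yl)-3-(trifluoromethanesulfonyloxy)cyclohex-3-en-1-yl]propanoate, via potassium enolate 21 (not isolated)
Conditions: KHMDS, THF, −78 °C (ketone added to base); PhNTf2, −78 to 0 °C; sat. aq NH4Cl
Reagents that add atoms: N-phenylbis(trifluoromethanesulfonimide), O=S(=O)(N(c1ccccc1)S(=O)(=O)C(F)(F)F)C(F)(F)F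
Why: Kinetic deprotonation with a bulky amide removes a C4 proton and not the shielded tertiary C2–H, so the aryloxide is not expelled, and O-sulfonylation (enol triflate formation) fixes the C3=C4 double bond without touching a stereocentre.

Step 8
Reactants: 22 the enol triflate of step 7; 23 methylzinc chloride
Product: 24 tert-butyl 3-[(1R,2R,6R)-1,3-dimethyl-2-{[(2-oxo-2H-chromen-7-yl)oxy]methyl}-6-(prop-1-en-2-yl)cyclohex-3-en-1-yl]propanoate
Conditions: MeZnCl (1.5 equiv), Pd(dppf)Cl2 (5 mol %), THF, 50 °C
Reagents that add atoms: methylzinc chloride, C[Zn]Cl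
Why: Negishi coupling replaces the triflate by methyl with the double bond held in place; the organozinc reagent tolerates the coumarin lactone and the ester, and the homoallylic aryl ether cannot ionise to a π-allyl complex.

Step 9
Reactants: 24 tert-butyl 3-[(1R,2R,6R)-1,3-dimethyl-2-{[(2-oxo-2H-chromen-7-yl)oxy]methyl}-6-(prop-1-en-2-yl)cyclohex-3-en-1-yl]propanoate
Product: 26 3-[(1R,2R,6R)-1,3-dimethyl-2-{[(2-oxo-2H-chromen-7-yl)oxy]methyl}-6-(prop-1-en-2-yl)cyclohex-3-en-1-yl]propanoic acid, via trimethylsilyl ester 25 (not isolated)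
Conditions: TMSOTf, 2,6-lutidine, CH2Cl2, 0 °C to rt; aq buffer pH 4
Reagents that add atoms: none
Why: Silyl-triflate-mediated cleavage of a tert-butyl ester (loss of isobutene, then hydrolysis of the silyl ester on work-up) runs in a buffered, non-protic medium that should spare the acid-sensitive isopropenyl and trisubstituted alkenes, the aryl ether and the lactone.

**Compound list**
1 | 2-methylcyclopent-2-en-1-one | CC1=CCCC1=O | starting material
2 | isopropenylmagnesium bromide | C=C(C)[Mg]Br | starting material
3 | bromomagnesium enolate of 4 | C=C(C)[C@H]1CCC(O[Mg]Br)=C1C | intermediate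
4 | (3S)-2-methyl-3-(prop-1-en-2-yl)cyclopentan-1-one (C2 epimers) | C=C(C)[C@H]1CCC(=O)C1C | intermediate
5 | (R)-1-phenylethylamine | N[C@H](C)c1ccccc1 | starting material
6 | tert-butyl acrylate | C=CC(=O)OC(C)(C)C | starting material
7 | ketimine of 4 with 5 | C=C(C)[C@H]1CCC(=N[C@H](C)c2ccccc2)C1C | intermediate
8 | ketimine of 9 with 5 | C=C(C)[C@H]1CCC(=N[C@H](C)c2ccccc2)[C@]1(C)CCC(=O)OC(C)(C)C | intermediate
9 | tert-butyl 3-[(1R,5R)-1-methyl-2-oxo-5-(prop-1-en-2-yl)cyclopentyl]propanoate | C=C(C)[C@H]1CCC(=O)[C@]1(C)CCC(=O)OC(C)(C)C | intermediate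
10 | dibromomethane | BrCBr | starting material
11 | tert-butyl 3-[(1R,2R,5R)-2-(dibromomethyl)-2-hydroxy-1-methyl-5-(prop-1-en-2-yl)cyclopentyl]propanoate (OH cis to methyl and isopropenyl) | C=C(C)[C@H]1CC[C@](O)(C(Br)Br)[C@]1(C)CCC(=O)OC(C)(C)C | intermediate
12 | formaldehyde (monomer from paraformaldehyde) | C=O | starting material
13 | lithium alkoxide / bromo(lithio)methyl carbenoid from 11 | C=C(C)[C@H]1CC[C@](O[Li])(C([Li])Br)[C@]1(C)CCC(=O)OC(C)(C)C | intermediate
14 | ring-enlarged lithium enolate (C3=C2) | C=C(C)[C@H]1CCC(O[Li])=C[C@]1(C)CCC(=O)OC(C)(C)C | intermediate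
15 | tert-butyl 3-[(1R,6R)-2-(hydroxymethyl)-1-methyl-3-oxo-6-(prop-1-en-2-yl)cyclohexyl]propanoate (C2 epimers) | C=C(C)[C@H]1CCC(=O)C(CO)[C@]1(C)CCC(=O)OC(C)(C)C | intermediate
16 | methanesulfonate of 15 | C=C(C)[C@H]1CCC(=O)C(COS(C)(=O)=O)[C@]1(C)CCC(=O)OC(C)(C)C | intermediate
17 | tert-butyl 3-[(1R,6R)-1-methyl-2-methylidene-3-oxo-6-(prop-1-en-2-yl)cyclohexyl]propanoate | C=C(C)[C@H]1CCC(=O)C(=C)[C@]1(C)CCC(=O)OC(C)(C)C | intermediate
18 | umbelliferone (7-hydroxy-2H-chromen-2-one) | Oc1ccc2ccc(=O)oc2c1 | starting material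
19 | tert-butyl 3-[(1R,2R,6R)-1-methyl-3-oxo-2-{[(2-oxo-2H-chromen-7-yl)oxy]methyl}-6-(prop-1-en-2-yl)cyclohexyl]propanoate | C=C(C)[C@H]1CCC(=O)[C@@H](COc2ccc3ccc(=O)oc3c2)[C@]1(C)CCC(=O)OC(C)(C)C | intermediate
20 | N-phenylbis(trifluoromethanesulfonimide) | O=S(=O)(N(c1ccccc1)S(=O)(=O)C(F)(F)F)C(F)(F)F | starting material
21 | potassium enolate (C3=C4) of 19 | C=C(C)[C@H]1CC=C(O[K])[C@@H](COc2ccc3ccc(=O)oc3c2)[C@]1(C)CCC(=O)OC(C)(C)C | intermediate
22 | enol triflate of 19 (1R,2R,6R) | C=C(C)[C@H]1CC=C(OS(=O)(=O)C(F)(F)F)[C@@H](COc2ccc3ccc(=O)oc3c2)[C@]1(C)CCC(=O)OC(C)(C)C | intermediate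
23 | methylzinc chloride | C[Zn]Cl | starting material
24 | tert-butyl ester of the target (1R,2R,6R) | C=C(C)[C@H]1CC=C(C)[C@@H](COc2ccc3ccc(=O)oc3c2)[C@]1(C)CCC(=O)OC(C)(C)C | intermediate
25 | trimethylsilyl ester of the target | C=C(C)[C@H]1CC=C(C)[C@@H](COc2ccc3ccc(=O)oc3c2)[C@]1(C)CCC(=O)O[Si](C)(C)C | intermediate
26 | 3-[(1R,2R,6R)-1,3-dimethyl-2-{[(2-oxo-2H-chromen-7-yl)oxy]methyl}-6-(prop-1-en-2-yl)cyclohex-3-en-1-yl]propanoic acid | C=C(C)[C@H]1CC=C(C)[C@@H](COc2ccc3ccc(=O)oc3c2)[C@]1(C)CCC(=O)O | target

Total steps: 9. Longest linear sequence: 9 steps (from 1).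

**Steps most likely to fail**

Step 4. The ring CH2 may migrate instead of the quaternary carbon. The carbenoid may be protonated or may close to an epoxide. The new enolate may also acylate itself on the ester arm (five-membered Dieckmann-type closure) before formaldehyde arrives.
Fallback, from 9 back to 15: the shift is run in a cationoid, copper-assisted manner and the enolate is made separately.
- Bis(phenylsulfanyl)methyllithium is added to 9 to give the bis(phenylsulfanyl)methyl carbinol F1.
- Copper(I) triflate with i-Pr2NEt removes one thiolate and triggers the pinacol-type shift of the more substituted carbon, giving the ring-enlarged 2-(phenylsulfanyl)cyclohexanone F2.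
- SmI2 in THF at −78 °C cleaves the C–S bond to the same regiodefined enolate, which is hydroxymethylated with formaldehyde to 15.

Step 6. The addition may reverse, facial selectivity in the enolate protonation may be poor, and the aryloxide may be lost under base in the following step.
Fallback, from 17 back to 24: a group that cannot leave as an anion is placed on the exocyclic carbon, and the aryl ether is made last.
- Cu-catalysed conjugate borylation (B2pin2, CuCl, NaOt-Bu, a diphosphine, MeOH) sets C2 by the same axial protonation and gives the β-boryl ketone F3.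
- NaBO3 gives the (2R)-hydroxymethyl ketone F4.
- TBSCl/imidazole gives the silyl ether F5.
- KHMDS/PhNTf2 gives the enol triflate F6.
- MeZnCl/Pd gives the methyl cyclohexene F7.
- TBAF gives the homoallylic primary alcohol F8.
- Mitsunobu etherification of F8 with 18 (PPh3, DIAD) gives 24.

Step 1. The branched sp2 Grignard reagent may give low enantioselectivity or competing 1,2-addition.
Fallback, from 1 back to 9: the absolute configuration is taken from the auxiliary instead of a catalyst.
- Achiral CuI/TMSCl-promoted addition of 2 to 1 gives the racemic ketone F9, which is carried into the imine Michael addition of step 2 with 5.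
- The (3S)-series is matched and gives 9.
- The (3R)-series is mismatched, reacts more slowly and should give mainly the cis diastereomer F10, which is removed by chromatography.

**Further compounds**
F1 | step 4 | tert-butyl 3-[(1R,2R,5R)-2-[bis(phenylsulfanyl)methyl]-2-hydroxy-1-methyl-5-(prop-1-en-2-yl)cyclopentyl]propanoate | C=C(C)[C@H]1CC[C@](O)(C(Sc2ccccc2)Sc2ccccc2)[C@]1(C)CCC(=O)OC(C)(C)C
F2 | step 4 | tert-butyl 3-[(1R,6R)-1-methyl-3-oxo-2-(phenylsulfanyl)-6-(prop-1-en-2-yl)cyclohexyl]propanoate (C2 epimers) | C=C(C)[C@H]1CCC(=O)C(Sc2ccccc2)[C@]1(C)CCC(=O)OC(C)(C)C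
F3 | step 6 | tert-butyl 3-[(1R,2S,6R)-1-methyl-3-oxo-6-(prop-1-en-2-yl)-2-[(4,4,5,5-tetramethyl-1,3,2-dioxaborolan-2-yl)methyl]cyclohexyl]propanoate | C=C(C)[C@H]1CCC(=O)[C@@H](CB2OC(C)(C)C(C)(C)O2)[C@]1(C)CCC(=O)OC(C)(C)C
F4 | step 6 | tert-butyl 3-[(1R,2R,6R)-2-(hydroxymethyl)-1-methyl-3-oxo-6-(prop-1-en-2-yl)cyclohexyl]propanoate | C=C(C)[C@H]1CCC(=O)[C@@H](CO)[C@]1(C)CCC(=O)OC(C)(C)C
F5 | step 6 | tert-butyldimethylsilyl ether of F4 | C=C(C)[C@H]1CCC(=O)[C@@H](CO[Si](C)(C)C(C)(C)C)[C@]1(C)CCC(=O)OC(C)(C)C
F6 | step 6 | enol triflate (C3=C4) of F5 | C=C(C)[C@H]1CC=C(OS(=O)(=O)C(F)(F)F)[C@@H](CO[Si](C)(C)C(C)(C)C)[C@]1(C)CCC(=O)OC(C)(C)C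
F7 | step 6 | tert-butyl 3-[(1R,2R,6R)-2-{[(tert-butyldimethylsilyl)oxy]methyl}-1,3-dimethyl-6-(prop-1-en-2-yl)cyclohex-3-en-1-yl]propanoate | C=C(C)[C@H]1CC=C(C)[C@@H](CO[Si](C)(C)C(C)(C)C)[C@]1(C)CCC(=O)OC(C)(C)C
F8 | step 6 | tert-butyl 3-[(1R,2R,6R)-2-(hydroxymethyl)-1,3-dimethyl-6-(prop-1-en-2-yl)cyclohex-3-en-1-yl]propanoate | C=C(C)[C@H]1CC=C(C)[C@@H](CO)[C@]1(C)CCC(=O)OC(C)(C)C
F9 | step 1 | racemic 2-methyl-3-(prop-1-en-2-yl)cyclopentan-1-one | C=C(C)C1CCC(=O)C1C
F10 | step 1 | tert-butyl 3-[(1R,5S)-1-methyl-2-oxo-5-(prop-1-en-2-yl)cyclopentyl]propanoate | C=C(C)[C@@H]1CCC(=O)[C@]1(C)CCC(=O)OC(C)(C)C
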